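The cyclohexane ring is closed last, between the ring CH that bears the side chain (C1) and the neighbouring arene carbon (C8a). The acetoxymethyl carbon (C20) is carried as the carbonyl of a cis-β-lactone that runs through the side-chain CH (C11) to an oxygen on C1; a cinchona-catalysed ketene–aldehyde cyclocondensation joins both halves and sets C11 and C1–O. In the key step a Lewis acid lets C8a, para to a catechol oxygen, displace the lactone oxygen at C1 with inversion: ring closure, the C1 configuration (trans to the ring methyl) and a free C20 acid result together. The two CHMe centres come from a redox-relay Heck arylation and the chiral pool.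

Key step: step 10

Locants (target numbering, used in all names): C1 = ring CH bearing the side chain, C2/C3 = ring CH2, C4 = ring CHMe, C4a/C5(OH)/C6(OH)/C7(CO2H)/C8(H)/C8a = arene, C11 = side-chain CH, C12–C14 = CH2, C15 = CHMe, C16 = CH2OH, C20 = CH2OAc on C11. The target is (1S,4R,11S,15S), with the C1 side chain trans to the C4 methyl.

Assumption: the absolute sense of induction in the two catalyst-controlled steps (4 and 9) is assigned from the accepted models for these catalyst classes; if either proved opposite, the enantiomeric ligand (step 4) or O-TMS-quinine (step 9) would be used with no other change.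

Step 1
Reactants: 1 3,6-dibromobenzene-1,2-diol
Product: 2 4,7-dibromo-2,2-diphenyl-1,3-benzodioxole
Conditions: Ph2CCl2 (1.2 equiv), neat, 160 °C
Reagents that add atoms: dichlorodiphenylmethane, ClC(Cl)(c1ccccc1)c1ccccc1
Why: Catechol ketalisation with a gem-dichloride (double O-alkylation) should give the diphenylmethylene ketal, which holds both oxygens coplanar with the ring as donors for step 10 and is removed by hydrogenolysis in step 13.

Step 2
Reactants: 2 4,7-dibromo-2,2-diphenyl-1,3-benzodioxole
Product: 4 benzyl 7-bromo-2,2-diphenyl-1,3-benzodioxole-4-carboxylate, via aryllithium 3 (not isolated)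
Conditions: n-BuLi (1.0 equiv), THF, −78 °C; then cannulated into ClCO2Bn (3 equiv), THF, −78 °C
Reagents that add atoms: benzyl chloroformate, O=C(Cl)OCc1ccccc1
Why: Bromine–lithium exchange on the symmetric dibromide should stop at the mono-aryllithium, and inverse addition to excess chloroformate (C-acylation) should give the benzyl ester without double addition.

Step 3
Reactants: 4 benzyl 7-bromo-2,2-diphenyl-1,3-benzodioxole-4-carboxylate
Product: 5 [7-(benzyloxycarbonyl)-2,2-diphenyl-1,3-benzodioxol-4-yl]boronic acid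
Conditions: B2(OH)4, XPhos-Pd-G2 (2 mol %), XPhos, KOAc, EtOH, 80 °C
Reagents that add atoms: tetrahydroxydiboron, OB(O)B(O)O
Why: Miyaura-type borylation of an aryl bromide activated by the para ester should give the boronic acid directly, the ester and ketal being inert to acetate base.

Step 4
Reactants: 5 [7-(benzyloxycarbonyl)-2,2-diphenyl-1,3-benzodioxol-4-yl]boronic acid; 6 (Z)-pent-3-en-1-ol
Product: 7 benzyl 7-[(2R)-5-oxopentan-2-yl]-2,2-diphenyl-1,3-benzodioxole-4-carboxylate
Conditions: Pd(MeCN)2(OTs)2 (6 mol %), Cu(OTf)2 (6 mol %), (S)-5-CF3-tBu-PyrOx (13 mol %), 3 Å MS, O2 (1 atm), DMF, rt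
Reagents that add atoms: none
Why: Enantioselective redox-relay oxidative Heck arylation: aryl–Pd should insert the alkene with the aryl at the carbon remote from OH, the PyrOx ligand selecting the alkene face and so setting C4 (R), after which Pd walks by β-hydride elimination/reinsertion to the carbinol carbon and is released as the aldehyde.

Step 5
Reactants: 8 (R)-3-bromo-2-methylpropan-1-ol
Product: 9 (R)-[(3-bromo-2-methylpropoxy)methyl]benzene
Conditions: BnOC(=NH)CCl3, TfOH (cat.), CH2Cl2/cyclohexane, 0 °C to rt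
Reagents that add atoms: benzyl 2,2,2-trichloroacetimidate, N=C(OCc1ccccc1)C(Cl)(Cl)Cl
Why: Acid-catalysed O-benzylation with the trichloroacetimidate avoids base (no oxetane closure or elimination of the bromo alcohol) and leaves the chiral-pool stereocentre (future C15) untouched.

Step 6
Reactants: 9 (R)-[(3-bromo-2-methylpropoxy)methyl]benzene; 10 5-bromopent-1-ene
Product: 12 (S)-{[(2-methyloct-7-en-1-yl)oxy]methyl}benzene, via Grignard reagent 11 (not isolated)
Conditions: 10, Mg, THF; then 9, Li2CuCl4 (5 mol %), THF, −20 °C to rt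
Reagents that add atoms: none
Why: Copper-catalysed sp3–sp3 coupling of a Grignard reagent with a primary bromide (Kochi–Tamura type) should extend the chain; the stereocentre is β to the reacting carbon and is not affected (the descriptor changes only by priority).

Step 7
Reactants: 12 (S)-{[(2-methyloct-7-en-1-yl)oxy]methyl}benzene
Product: 13 (S)-7-(benzyloxy)-6-methylheptanoic acid
Conditions: OsO4 (1 mol %), Oxone (4 equiv), DMF, rt
Reagents that add atoms: Oxone (potassium peroxymonosulfate), [K+].[O-]S(=O)(=O)OO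
Why: OsO4/Oxone oxidative cleavage should convert the terminal alkene directly into the carboxylic acid with loss of the terminal carbon, the benzyl ether being tolerated.

Step 8
Reactants: 13 (S)-7-(benzyloxy)-6-methylheptanoic acid
Product: 14 (S)-7-(benzyloxy)-6-methylheptanoyl chloride
Conditions: (COCl)2, DMF (cat.), CH2Cl2, 0 °C to rt
Reagents that add atoms: oxalyl chloride, O=C(Cl)C(=O)Cl
Why: Standard acid chloride formation under Vilsmeier catalysis; no stereocentre is involved.

Step 9
Reactants: 7 benzyl 7-[(2R)-5-oxopentan-2-yl]-2,2-diphenyl-1,3-benzodioxole-4-carboxylate; 14 (S)-7-(benzyloxy)-6-methylheptanoyl chloride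
Product: 16 benzyl 7-{(2R)-4-[(2R,3S)-3-[(4S)-5-(benzyloxy)-4-methylpentyl]-4-oxooxetan-2-yl]butan-2-yl}-2,2-diphenyl-1,3-benzodioxole-4-carboxylate, via alkylketene 15 (not isolated)
Conditions: O-TMS-quinidine (10 mol %), LiClO4, iPr2NEt, CH2Cl2/Et2O, −78 °C, slow addition of 14 (2 equiv)
Reagents that add atoms: none
Why: Cinchona alkaloid/lithium-catalysed acyl halide–aldehyde cyclocondensation (formal ketene–aldehyde [2+2]): the alkaloid-bound ammonium enolate of ketene 15 adds to the Li-activated aldehyde through a closed transition state, which should give the cis-β-lactone and set C11 (S) and the C1–O centre (R) under catalyst control.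

Step 10
Reactants: 16 benzyl 7-{(2R)-4-[(2R,3S)-3-[(4S)-5-(benzyloxy)-4-methylpentyl]-4-oxooxetan-2-yl]butan-2-yl}-2,2-diphenyl-1,3-benzodioxole-4-carboxylate
Product: 17 (2S,6S)-7-(benzyloxy)-2-[(1S,4R)-7-(benzyloxycarbonyl)-4-methyl-5,6-(diphenylmethylenedioxy)-1,2,3,4-tetrahydronaphthalen-1-yl]-6-methylheptanoic acid
Conditions: BF3·OEt2 (2 equiv), CH2Cl2, −78 to 0 °C; aqueous work-up
Reagents that add atoms: none
Why: BF3 coordinates the lactone carbonyl and the strained C1–O bond breaks as C8a attacks C1 from the rear (SN2-like Friedel–Crafts alkylation with alkyl–oxygen fission), rearomatisation leaving the C20 carboxylic acid. The closest known reaction types are the Lewis-acid Friedel–Crafts alkylation of arenes by β-lactones and the invertive Lewis-acid opening of β-lactones at the β-carbon by internal weak nucleophiles. The cyclohexane ring closes in the 6-exo-tet mode, the leaving oxygen lying outside the new ring. C1 is the only new stereocentre: inversion of the (R)-C1–O centre from step 9 should give (1S), with the side chain pseudoaxial and trans to the pseudoaxial C4 methyl (both avoid the peri positions), so the stereospecific course and the ring conformation reinforce each other while C11 is carried unchanged. Regiochemistry is secured because C8a (para to the C6 dioxole oxygen, meta to the ester) is the only arene carbon the C4a tether can bring to C1, and attack at the acyl carbon would need an eight-membered ring. The step needs substitution to outrun elimination or decarboxylation of the activated lactone, which the six-membered intramolecular transition state and the coplanar, donating dioxole oxygen should favour.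

Step 11
Reactants: 17 (2S,6S)-7-(benzyloxy)-2-[(1S,4R)-7-(benzyloxycarbonyl)-4-methyl-5,6-(diphenylmethylenedioxy)-1,2,3,4-tetrahydronaphthalen-1-yl]-6-methylheptanoic acid
Product: 18 (2S,6S)-7-(benzyloxy)-2-[(1S,4R)-7-(benzyloxycarbonyl)-4-methyl-5,6-(diphenylmethylenedioxy)-1,2,3,4-tetrahydronaphthalen-1-yl]-6-methylheptan-1-ol
Conditions: BH3·THF, THF, 0 °C to rt; aq. NH4Cl
Reagents that add atoms: none
Why: Borane should reduce the free carboxylic acid (via the acyloxyborane) much faster than the aryl benzyl ester, and the non-basic conditions leave the α-stereocentre C11 intact.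

Step 12
Reactants: 18 (2S,6S)-7-(benzyloxy)-2-[(1S,4R)-7-(benzyloxycarbonyl)-4-methyl-5,6-(diphenylmethylenedioxy)-1,2,3,4-tetrahydronaphthalen-1-yl]-6-methylheptan-1-ol
Product: 19 (2S,6S)-7-(benzyloxy)-2-[(1S,4R)-7-(benzyloxycarbonyl)-4-methyl-5,6-(diphenylmethylenedioxy)-1,2,3,4-tetrahydronaphthalen-1-yl]-6-methylheptyl acetate
Conditions: Ac2O, pyridine, DMAP (cat.), CH2Cl2, 0 °C to rt
Reagents that add atoms: acetic anhydride, CC(=O)OC(C)=O
Why: DMAP-catalysed acylation of the only free hydroxyl group should install the C20 acetate while C16 is still a benzyl ether.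

Step 13
Reactants: 19 (2S,6S)-7-(benzyloxy)-2-[(1S,4R)-7-(benzyloxycarbonyl)-4-methyl-5,6-(diphenylmethylenedioxy)-1,2,3,4-tetrahydronaphthalen-1-yl]-6-methylheptyl acetate
Product: 20 (5R,8S)-8-[(2S,6S)-1-acetoxy-7-hydroxy-6-methylheptan-2-yl]-3,4-dihydroxy-5-methyl-5,6,7,8-tetrahydronaphthalene-2-carboxylic acid (CNP0191669.1)
Conditions: H2 (1 atm), Pd(OH)2/C, EtOAc/EtOH, rt
Reagents that add atoms: none
Why: Hydrogenolysis should cleave the benzyl ester, the benzyl ether and the diphenylmethylene ketal in one operation under neutral conditions, leaving the acetate and all four stereocentres untouched.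

Compound list
1 | 3,6-dibromobenzene-1,2-diol | Oc1c(Br)ccc(Br)c1O | starting material
2 | 4,7-dibromo-2,2-diphenyl-1,3-benzodioxole | Brc1ccc(Br)c2OC(c3ccccc3)(c3ccccc3)Oc12 | intermediate
3 | (7-bromo-2,2-diphenyl-1,3-benzodioxol-4-yl)lithium | [Li]c1ccc(Br)c2OC(c3ccccc3)(c3ccccc3)Oc12 | intermediate
4 | benzyl 7-bromo-2,2-diphenyl-1,3-benzodioxole-4-carboxylate | O=C(OCc1ccccc1)c1ccc(Br)c2OC(c3ccccc3)(c3ccccc3)Oc12 | intermediate
5 | [7-(benzyloxycarbonyl)-2,2-diphenyl-1,3-benzodioxol-4-yl]boronic acid | OB(O)c1ccc(C(=O)OCc2ccccc2)c2OC(c3ccccc3)(c3ccccc3)Oc12 | intermediate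
6 | (Z)-pent-3-en-1-ol | C/C=C\CCO | starting material
7 | benzyl 7-[(2R)-5-oxopentan-2-yl]-2,2-diphenyl-1,3-benzodioxole-4-carboxylate | O=CCC[C@@H](C)c1ccc(C(=O)OCc2ccccc2)c2OC(c3ccccc3)(c3ccccc3)Oc12 | intermediate
8 | (R)-3-bromo-2-methylpropan-1-ol | OC[C@@H](C)CBr | starting material
9 | (R)-[(3-bromo-2-methylpropoxy)methyl]benzene | BrC[C@H](C)COCc1ccccc1 | intermediate
10 | 5-bromopent-1-ene | C=CCCCBr | starting material
11 | pent-4-en-1-ylmagnesium bromide | C=CCCC[Mg]Br | intermediate
12 | (S)-{[(2-methyloct-7-en-1-yl)oxy]methyl}benzene | C=CCCCC[C@H](C)COCc1ccccc1 | intermediate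
13 | (S)-7-(benzyloxy)-6-methylheptanoic acid | OC(=O)CCCC[C@H](C)COCc1ccccc1 | intermediate
14 | (S)-7-(benzyloxy)-6-methylheptanoyl chloride | ClC(=O)CCCC[C@H](C)COCc1ccccc1 | intermediate
15 | (S)-7-(benzyloxy)-6-methylhept-1-en-1-one (alkylketene) | O=C=CCCC[C@H](C)COCc1ccccc1 | intermediate
16 | cis-β-lactone: benzyl 7-{(2R)-4-[(2R,3S)-3-[(4S)-5-(benzyloxy)-4-methylpentyl]-4-oxooxetan-2-yl]butan-2-yl}-2,2-diphenyl-1,3-benzodioxole-4-carboxylate | O=C1O[C@H](CC[C@@H](C)c2ccc(C(=O)OCc3ccccc3)c3OC(c4ccccc4)(c4ccccc4)Oc23)[C@@H]1CCC[C@H](C)COCc1ccccc1 | intermediate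
17 | (1S,4R,11S,15S)-tetralin C20 acid: (2S,6S)-7-(benzyloxy)-2-[(1S,4R)-7-(benzyloxycarbonyl)-4-methyl-5,6-(diphenylmethylenedioxy)-1,2,3,4-tetrahydronaphthalen-1-yl]-6-methylheptanoic acid | OC(=O)[C@@H](CCC[C@H](C)COCc1ccccc1)[C@@H]1CC[C@@H](C)c2c1cc(C(=O)OCc3ccccc3)c3OC(c4ccccc4)(c4ccccc4)Oc23 | intermediate
18 | C20 alcohol: (2S,6S)-7-(benzyloxy)-2-[(1S,4R)-7-(benzyloxycarbonyl)-4-methyl-5,6-(diphenylmethylenedioxy)-1,2,3,4-tetrahydronaphthalen-1-yl]-6-methylheptan-1-ol | OC[C@@H](CCC[C@H](C)COCc1ccccc1)[C@@H]1CC[C@@H](C)c2c1cc(C(=O)OCc3ccccc3)c3OC(c4ccccc4)(c4ccccc4)Oc23 | intermediate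
19 | C20 acetate: (2S,6S)-7-(benzyloxy)-2-[(1S,4R)-7-(benzyloxycarbonyl)-4-methyl-5,6-(diphenylmethylenedioxy)-1,2,3,4-tetrahydronaphthalen-1-yl]-6-methylheptyl acetate | CC(=O)OC[C@@H](CCC[C@H](C)COCc1ccccc1)[C@@H]1CC[C@@H](C)c2c1cc(C(=O)OCc3ccccc3)c3OC(c4ccccc4)(c4ccccc4)Oc23 | intermediate
20 | (5R,8S)-8-[(2S,6S)-1-acetoxy-7-hydroxy-6-methylheptan-2-yl]-3,4-dihydroxy-5-methyl-5,6,7,8-tetrahydronaphthalene-2-carboxylic acid (CNP0191669.1) | CC(=O)OC[C@@H](CCC[C@H](C)CO)[C@@H]1CC[C@@H](C)c2c1cc(C(=O)O)c(O)c2O | target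

Total step count: 13
Longest linear sequence: 9 steps (1 → 2 → 4 → 5 → 7 → 16 → 17 → 18 → 19 → 20; the side-chain branch 8 → 9 → 12 → 13 → 14 → 16 → 20 is equally long)

Steps most likely to fail

Step 10 (key ring closure). The activated lactone may eliminate, decarboxylate or ionise (with loss of stereospecificity) faster than the only moderately nucleophilic arene attacks, and the Lewis acid may open the diphenylmethylene ketal.

Step 4 (redox-relay Heck). Protodeboronation or homocoupling of the ortho-oxygenated, electron-poor boronic acid may outrun insertion, and the site or face selectivity of the migratory insertion may erode. The fallback sets out from 4: Suzuki–Miyaura vinylation (potassium vinyltrifluoroborate, PdCl2(dppf), Cs2CO3, THF/H2O) would give the styrene F1. Nickel-catalysed asymmetric hydrovinylation (ethylene 1 atm, [(allyl)NiBr]2, chiral phosphoramidite, NaBArF, CH2Cl2, −78 °C) would give the (R)-3-aryl-but-1-ene F2. Rhodium-catalysed linear hydroformylation (Rh(acac)(CO)2, Xantphos, CO/H2, toluene) would come back to the route at 7.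

Step 9 (cyclocondensation). Dimerisation of the long-chain ketene may outrun addition to the aldehyde, or the cis and facial selectivity may erode. The fallback sets out from 14 and 7 and builds the same lactone by an auxiliary aldol. N-Acylation of lithiated (S)-4-benzyloxazolidin-2-one with 14 would give the imide F3. A boron-mediated Evans syn-aldol reaction with 7 (Bu2BOTf, iPr2NEt, CH2Cl2, −78 to 0 °C) would give the syn adduct F4 with C11 (S) and C1–OH (R). LiOH/H2O2 (THF/H2O, 0 °C) would give the β-hydroxy acid F5. Lactonisation through carboxyl activation (PhSO2Cl, pyridine, 0 °C; retention at C1) would come back to the route at 16.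

Further compounds
F1 | step 4 | benzyl 7-ethenyl-2,2-diphenyl-1,3-benzodioxole-4-carboxylate | C=Cc1ccc(C(=O)OCc2ccccc2)c2OC(c3ccccc3)(c3ccccc3)Oc12
F2 | step 4 | benzyl 7-[(2R)-but-3-en-2-yl]-2,2-diphenyl-1,3-benzodioxole-4-carboxylate | C=C[C@@H](C)c1ccc(C(=O)OCc2ccccc2)c2OC(c3ccccc3)(c3ccccc3)Oc12
F3 | step 9 | (4S)-4-benzyl-3-[(6S)-7-(benzyloxy)-6-methylheptanoyl]-1,3-oxazolidin-2-one | O=C(CCCC[C@H](C)COCc1ccccc1)N1[C@@H](Cc2ccccc2)COC1=O
F4 | step 9 | (4S)-4-benzyl-3-{(2S,3R,6R)-2-[(4S)-5-(benzyloxy)-4-methylpentyl]-6-[7-(benzyloxycarbonyl)-2,2-diphenyl-1,3-benzodioxol-4-yl]-3-hydroxyheptanoyl}-1,3-oxazolidin-2-one | O=C([C@@H](CCC[C@H](C)COCc1ccccc1)[C@H](O)CC[C@@H](C)c1ccc(C(=O)OCc2ccccc2)c2OC(c3ccccc3)(c3ccccc3)Oc12)N1[C@@H](Cc2ccccc2)COC1=O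
F5 | step 9 | (2S,3R,6R)-2-[(4S)-5-(benzyloxy)-4-methylpentyl]-6-[7-(benzyloxycarbonyl)-2,2-diphenyl-1,3-benzodioxol-4-yl]-3-hydroxyheptanoic acid | OC(=O)[C@@H](CCC[C@H](C)COCc1ccccc1)[C@H](O)CC[C@@H](C)c1ccc(C(=O)OCc2ccccc2)c2OC(c3ccccc3)(c3ccccc3)Oc12
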